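## Retrosynthetic overview
1. Mitorubrinic acid (12) comes from a radical C7–O coupling of 7-H azaphilone 8 with orsellic acid (11). This step sets the C7 quaternary (R) centre.
2. Azaphilone 8 comes from a glyoxylic acid condensation at the 3-methyl group of benzopyrylium 6. Compound 6 comes from Vilsmeier formylation and cyclodehydration of 2-methylresorcinol 5.
3. Resorcinol 5 comes from a Collie-type aldol cyclisation of triketone 4. Triketone 4 comes from dianion acylation of 3-methylpentane-2,4-dione (3) with ketal ester 2, which is made from methyl acetoacetate (1).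
4. Orsellic acid (11) comes from methyl acetoacetate (1) and diketene (9) via tetraketide ester 10.
5. Order of ring formation: benzene ring (step 3), then pyran ring (step 4), then dearomatising C7 functionalisation that creates the cross-conjugated carbocyclic dione (step 8).

Assumptions: 7-H azaphilones (6, 8) exist as benzopyrylium-olate tautomers and are drawn as their keto forms. Orsellic acid is used with free phenols.

## Route

**Step 1**
Reactants: 1 (methyl acetoacetate)
Product: 2 (methyl 3,3-dimethoxybutanoate)
Conditions: HC(OMe)3, MeOH, cat. TsOH, rt, 12 h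
Reagents that add atoms: trimethyl orthoformate, COC(OC)OC; methanol, CO
Why: Acid-catalysed ketalisation masks the ketone. That leaves only one possible 6-ring aldol mode in step 3 and prevents chain-extension at that carbon in step 2.

**Step 2**
Reactants: 3 (3-methylpentane-2,4-dione), 2
Product: 4 (8,8-dimethoxy-3-methylnonane-2,4,6-trione)
Conditions: 3, NaH (1.0 equiv), THF, 0 °C; n-BuLi (1.05 equiv), 0 °C; then 2, 0 °C → rt; NH4Cl quench
Reagents that add atoms: none
Why: Harris/Weiler dianion C-acylation puts the new bond at the terminal carbanion (C1) of the 1,3-dianion and gives the 1,3,5-triketone.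

**Step 3**
Reactants: 4
Product: 5 (5-(2,2-dimethoxypropyl)-2-methylbenzene-1,3-diol)
Conditions: K2CO3, MeOH/H2O, 60 °C, 4 h
Reagents that add atoms: none
Why: Collie-type intramolecular aldol condensation and aromatisation of the 1,3,5-triketone (as for heptane-2,4,6-trione → orcinol). The only 6-ring mode is attack of the C1 methyl enolate on the C6 ketone, which puts the methyl between the two OH groups; the ketal survives base.

**Step 4**
Reactants: 5
Product: 6 (3,7-dimethyl-7H-isochromene-6,8-dione, the 7-H azaphilone; benzopyrylium-olate tautomer)
Conditions: POCl3 (1.2 equiv), DMF, 0 °C → rt, 2 h; then 48% aq HBF4, MeCN, 40 °C, 2 h; NaHCO3 to pH 5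
Reagents that add atoms: DMF, CN(C)C=O (source of the formyl carbon, C1); water, O
Why: Vilsmeier–Haack formylation occurs at the ring carbon ortho to one OH, para to the other and next to the alkyl group. Acid then removes the ketal, and the resulting 1,5-ketoaldehyde undergoes Dimroth-type cyclodehydration to the 2-benzopyrylium (pyran ring).

**Step 5**
Reactants: 6, 7 (glyoxylic acid)
Product: 8 ((E)-3-(7-methyl-6,8-dioxo-7H-isochromen-3-yl)acrylic acid)
Conditions: OHC-CO2H·H2O (3 equiv), AcOH/TFA (4:1), 70 °C, 8 h
Reagents that add atoms: none
Why: The 3-methyl group of the benzopyrylium is vinylogously acidic (via its anhydrobase), so aldol condensation with glyoxylic acid and dehydration give the thermodynamically favoured (E)-acrylic acid.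

**Step 6**
Reactants: 1, 9 (diketene)
Product: 10 (methyl 3,5,7-trioxooctanoate)
Conditions: 1 as dianion (NaH, then n-BuLi, THF, 0 °C; 2.5 equiv), then 9 (1.0 equiv), −78 → 0 °C
Reagents that add atoms: none
Why: The dianion is acetoacetylated at C4 by diketene (ring-opening acylation), giving the tetraketide chain.

**Step 7**
Reactants: 10
Product: 11 (orsellic acid, 2,4-dihydroxy-6-methylbenzoic acid)
Conditions: KOH (6 equiv), H2O, 80 °C, 6 h; then 2 M HCl, 0 °C
Reagents that add atoms: water, O (ester hydrolysis)
Why: Biomimetic Harris C2→C7 aldol cyclisation and aromatisation, followed by saponification in the same pot. The mixture is acidified cold to avoid decarboxylation.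

**Step 8**
Reactants: 8, 11
Product: 12 (mitorubrinic acid)
Conditions: 11 (2 equiv), Cu(OTf)2 (10 mol %), the appropriate Ph-box enantiomer (12 mol %), 2,6-lutidine (2 equiv), nBu4NBF4, MeCN, RVC(+)/Pt(–), 3 mA, 0 °C
Reagents that add atoms: none
Why: Proposed new method: the Cu(II)–box chelate of the 6,8-dioxygenated enolate of 8 is oxidised at the anode by single-electron transfer to a stabilised tertiary C7 radical. That radical is captured by a Cu(II) orsellate to give Cu(III), and C–O reductive elimination forms the tertiary ester face-selectively, setting 7R (one calibration run settles which ligand enantiomer gives it). The closest known reactions are Kharasch–Sosnovsky acyloxylation, Mn(III) α′-acyloxylation of enones and Cu/box asymmetric radical C–O coupling. The enolate is more oxidisable than orsellic acid, and the tertiary ester cannot epimerise.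

## Compound list
1 | methyl acetoacetate | CC(=O)CC(=O)OC | starting material
2 | methyl 3,3-dimethoxybutanoate | COC(=O)CC(C)(OC)OC | intermediate
3 | 3-methylpentane-2,4-dione | CC(=O)C(C)C(C)=O | starting material
4 | 8,8-dimethoxy-3-methylnonane-2,4,6-trione | CC(=O)C(C)C(=O)CC(=O)CC(C)(OC)OC | intermediate
5 | 5-(2,2-dimethoxypropyl)-2-methylbenzene-1,3-diol | Cc1c(O)cc(CC(C)(OC)OC)cc1O | intermediate
6 | 3,7-dimethyl-7H-isochromene-6,8-dione (7-H azaphilone) | CC1C(=O)C=C2C=C(C)OC=C2C1=O | intermediate
7 | glyoxylic acid | O=CC(=O)O | starting material
8 | (E)-3-(7-methyl-6,8-dioxo-7H-isochromen-3-yl)acrylic acid | CC1C(=O)C=C2C=C(/C=C/C(=O)O)OC=C2C1=O | intermediate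
9 | diketene | C=C1CC(=O)O1 | starting material
10 | methyl 3,5,7-trioxooctanoate | COC(=O)CC(=O)CC(=O)CC(C)=O | intermediate
11 | orsellic acid | Cc1cc(O)cc(O)c1C(=O)O | intermediate
12 | mitorubrinic acid | Cc1cc(O)cc(O)c1C(=O)O[C@]1(C)C(=O)C=C2C=C(/C=C/C(=O)O)OC=C2C1=O | target

## Totals
Total steps: 8. Longest linear sequence: 6 (1 → 2 → 4 → 5 → 6 → 8 → 12, i.e. steps 1, 2, 3, 4, 5, 8).

## Three steps most likely to fail
1. **Step 8 (enantioselective radical acyloxylation).** Risks are low ee, competing acyloxylation by the side-chain acid or oxidation of free orsellic acid. Fallback: Cu(II)/(–)-sparteine/O2 enantioselective hydroxylative dearomatisation of 8 to the 7-hydroxy azaphilone, then esterification with bis-TBS-orsellic acid chloride and fluoride deprotection.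
2. **Step 5 (glyoxylic acid condensation).** The electron-rich, deactivated benzopyrylium may react poorly, or glyoxylic acid may hydroxyalkylate ring C5. Fallback: convert 6 to the O,O-diacetyl benzopyrylium (Ac2O, HBF4), condense with tert-butyl glyoxylate, then deacylate under mild acid.
3. **Step 7 (tetraketide cyclisation).** Competing aldol mode (to the 3,5-dihydroxyphenylacetate), retro-Claisen cleavage, or incomplete hydrolysis of the hindered ester. Fallback: acetylacetone dianion + EtOAc → heptane-2,4,6-trione → Collie cyclisation to orcinol → Kolbe–Schmitt carboxylation to orsellic acid.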